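**Plan**
- Locants: β-carboline numbering for the core (C1, N2, C3, C4, C4a, C9a, N9), primed numbers for the 7'-methoxyindole. The retrosynthesis cuts C3'–CH2NMe2 (Mannich), N1'–Ts, N9–C8a (aryl amination) and then, in one step, the three piperidine bonds C4a–C4, C9a–C1 and N2–C3.
- Enabling feature: C9a carries nitrogen and C4a the aryl ether oxygen, so the dihydrofuran ring is a dearomatised 3-nitrobenzofuran (C9a = furan C3, with NO2 standing in for N9; C4a = furan C2, with the 2-bromophenyl group). The piperidine ring is acetaldehyde (C4–C3) plus N-methylmethanimine (C1–N2) annulated onto it.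
- Forward ring order: furan ring (Sonogashira/cyclisation on an iodonitrophenol), pyrrole ring (Bartoli reaction on the same nitro group), nitration of the furan carbon, piperidine ring (key step), indoline ring (C–N coupling), gramine side chain last.
- Stereochemistry: C4a comes from the chiral amine catalyst in the enamine addition; C9a is relayed from C4a (iminium anti to the aryl group, and only the cis-fused ring can close). Both centres are quaternary afterwards and cannot epimerise.

Key step: step 6

Assumption: the (S)-catalyst is taken to give the 4aS centre (synclinal transition state with the nitro group under the enamine nitrogen and the ring oxygen in the place of the β-aryl group of a nitrostyrene); if the addition shows the opposite sense, the (R)-catalyst is used and nothing else changes.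

**Route**

Step 1
Reactants: 1 3-methoxy-4-nitrophenol
Product: 2 2-iodo-5-methoxy-4-nitrophenol
Conditions: NIS (1.05 equiv), TFA (cat.), MeCN, rt
Reagents that add atoms: N-iodosuccinimide, O=C1CCC(=O)N1I
Why: Electrophilic aromatic iodination should go to the one carbon that is ortho to OH and para to OMe and is not flanked by two substituents, so a single mono-iodide is expected.

Step 2
Reactants: 2 2-iodo-5-methoxy-4-nitrophenol; 3 1-bromo-2-ethynylbenzene
Product: 5 2-(2-bromophenyl)-6-methoxy-5-nitrobenzofuran, via alkynylphenol 4 (not isolated)
Conditions: PdCl2(PPh3)2 (3 mol %), CuI (5 mol %), Et3N, DMF (degassed), rt then 70 °C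
Reagents that add atoms: none
Why: Sonogashira coupling at the C–I bond, which adds to zerovalent palladium far faster than the C–Br bond of 3, gives the o-alkynylphenol, whose phenoxide then closes onto the metal-activated alkyne (5-endo-dig heteroannulation), the usual one-pot route from 2-iodo-4-nitrophenols to 2-substituted 5-nitrobenzofurans.

Step 3
Reactants: 5 2-(2-bromophenyl)-6-methoxy-5-nitrobenzofuran
Product: 6 2-(2-bromophenyl)-5-methoxy-6H-furo[3,2-e]indole (ring numbering O3, N6; N–H free)
Conditions: CH2=CHMgBr (3.5 equiv), THF, −45 °C; aq. NH4Cl
Reagents that add atoms: vinylmagnesium bromide, C=C[Mg]Br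
Why: Bartoli indole synthesis, in which the nitro group with its required ortho substituent (OMe) is converted via the nitrosoarene and a [3,3]-sigmatropic shift of the N-aryl-O-vinylhydroxylamine onto the only free ortho carbon (benzofuran C4) into the 7'-methoxyindole, the aryl bromide being inert to the vinyl Grignard reagent at this temperature.

Step 4
Reactants: 6 2-(2-bromophenyl)-5-methoxy-6H-furo[3,2-e]indole
Product: 7 2-(2-bromophenyl)-5-methoxy-6-tosyl-6H-furo[3,2-e]indole
Conditions: NaH, DMF, 0 °C; TsCl, 0 °C → rt
Reagents that add atoms: p-toluenesulfonyl chloride, Cc1ccc(S(=O)(=O)Cl)cc1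
Why: N-sulfonylation of the indole sodium salt installs a group that lowers the nucleophilicity of the pyrrole ring for the nitration, makes the benzo ring a poorer donor toward the nitroalkene and survives until its reductive removal.

Step 5
Reactants: 7 2-(2-bromophenyl)-5-methoxy-6-tosyl-6H-furo[3,2-e]indole
Product: 8 2-(2-bromophenyl)-5-methoxy-1-nitro-6-tosyl-6H-furo[3,2-e]indole (the 2-aryl-3-nitrobenzofuran)
Conditions: fuming HNO3 (1.05 equiv), Ac2O, CH2Cl2, −40 → −20 °C
Reagents that add atoms: nitric acid, O[N+](=O)[O-]
Why: Electrophilic nitration with acetyl nitrate should take place at the enol-ether carbon of the 2-arylbenzofuran (attack there gives an oxocarbenium ion conjugated with the 2-aryl group), and one equivalent of this mild reagent at low temperature is chosen to spare the N-sulfonylpyrrole carbon C3' and the arene carbon C6'.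

Step 6
Reactants: 8 2-(2-bromophenyl)-5-methoxy-1-nitro-6-tosyl-6H-furo[3,2-e]indole; 9 acetaldehyde; 10 1,3,5-trimethyl-1,3,5-triazinane
Product: 13 cis-fused 4a-(2-bromophenyl)-9a-nitro-N-methylpiperidine hemiaminal (4aS,9aR; C3 epimers), via Michael aldehyde 11 (not isolated), via N-methylmethanimine 12 (not isolated)
Conditions: MeCHO (10 equiv), (S)-α,α-diphenylprolinol trimethylsilyl ether (20 mol %), 4-nitrophenol (20 mol %), 1,4-dioxane, rt; excess MeCHO removed in vacuo; then 10 (0.5 equiv), 40 °C
Reagents that add atoms: none
Why: Proposed new method: the enamine of acetaldehyde and the (S)-prolinol silyl ether should add to furan carbon C2 of 8 (the β-carbon of a β-aryloxy nitroalkene, future C4a) through an open synclinal transition state in which the nitro group lies under the enamine nitrogen, 4-nitrophenol then protonating the nitronate and releasing aldehyde 11; the closest known reaction type is the amine-catalysed Michael/aza-Henry/hemiaminalisation of aldehydes, nitroalkenes and imines to piperidines, together with dearomative conjugate additions to 3-nitrobenzofurans and 3-nitroindoles, none of which has used a 2-aryl-3-nitrobenzofuran. Once the excess acetaldehyde is gone, triazinane 10 acts as base and as source of imine 12, and the benzylic nitronate at C9a attacks the derived N-methyliminium ion in a nitro-Mannich step (C9a–C1). The secondary amine so formed closes the piperidine ring by 6-exo-trig addition of N2 to the aldehyde carbon C3, the hemiaminal carbon being left as a mixture that the next step removes. C4a is controlled by the catalyst, whose diphenyl(silyloxy)methyl group blocks one enamine face, and C9a by the substrate, the iminium ion coming in anti to the 2-bromophenyl group, with the reversible nitro-Mannich step draining any trans adduct because only cis-disposed CH2NHMe and CH2CHO arms can cyclise. The step needs attack at C2 without loss of the aryloxide, and the substrate secures this because the ring C2–O bond lies in the plane of the five-membered ring, orthogonal to the nitronate π system (the reverse of a 5-endo-trig closure), so that β-elimination is slow beside protonation and the Mannich reaction. Formaldimine is kept out of the first stage so that it cannot aminomethylate the acetaldehyde enamine.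

Step 7
Reactants: 13 cis-fused piperidine hemiaminal
Product: 14 (4aS,9aR)-4a-(2-bromophenyl)-2-methyl-9a-nitro piperidine fused to the 6-tosyl dihydrofuroindole
Conditions: NaBH(OAc)3, AcOH, ClCH2CH2Cl, rt
Reagents that add atoms: none
Why: As in the second half of a reductive amination, the N-methyl hemiaminal ionises in acetic acid to the cyclic iminium ion, which triacetoxyborohydride reduces to the N-methylpiperidine without touching the nitro group, the aryl bromide or the N-tosylindole.

Step 8
Reactants: 14 nitro piperidine
Product: 15 (4aS,9aR)-9a-amino-4a-(2-bromophenyl)-2-methyl piperidine fused to the 6-tosyl dihydrofuroindole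
Conditions: Zn dust, AcOH/THF, rt → 45 °C
Reagents that add atoms: none
Why: Dissolving-metal reduction of a tertiary aliphatic nitro group to the primary amine is the standard way of turning aza-Henry adducts into 1,2-diamines, zinc in acetic acid sparing the aryl bromide and the sulfonamide while the quaternary C9a cannot epimerise.

Step 9
Reactants: 15 amino aryl bromide
Product: 16 1'-tosyl-3'-de(dimethylaminomethyl) target (indoline ring closed; 4aS,9aR)
Conditions: Pd2(dba)3 (5 mol %), XPhos (12 mol %), Cs2CO3, toluene, 100 °C
Reagents that add atoms: none
Why: Intramolecular Buchwald–Hartwig amination, in which oxidative addition of the aryl bromide to zerovalent palladium and coupling with the cis-disposed primary amine through a six-membered palladacycle closes the indoline (N9–C8a), the cis relation of NH2 and aryl having been fixed in step 6.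

Step 10
Reactants: 16 N-tosyl pentacycle
Product: 17 3'-de(dimethylaminomethyl) target (free indole N–H; 4aS,9aR)
Conditions: Mg turnings, MeOH, ultrasound, rt
Reagents that add atoms: none
Why: Single-electron reductive cleavage of the indole N–S bond by magnesium in methanol releases a sulfinate and no methylating sulfonate ester, so the N-methylpiperidine cannot be quaternised, and the indoline N–H and the aryl ether are inert.

Step 11
Reactants: 17 de(dimethylaminomethyl) target
Product: 18 target CNP0318114.2 (4aS,9aR)
Conditions: Me2NH (40% aq.), CH2O (37% aq.), AcOH, 0 °C → rt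
Reagents that add atoms: formaldehyde, C=O; dimethylamine, CNC
Why: Mannich reaction, in which the iminium ion from formaldehyde and dimethylamine attacks the free indole at C3', by far its most nucleophilic position, to give the gramine side chain, while the hindered indoline nitrogen on the quaternary carbon forms at most a reversible aminal that is lost on basic work-up.

**Compound list**

1 | 3-methoxy-4-nitrophenol | COc1cc(O)ccc1[N+](=O)[O-] | starting material
2 | 2-iodo-5-methoxy-4-nitrophenol | COc1cc(O)c(I)cc1[N+](=O)[O-] | intermediate
3 | 1-bromo-2-ethynylbenzene | C#Cc1ccccc1Br | starting material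
4 | 2-[(2-bromophenyl)ethynyl]-5-methoxy-4-nitrophenol | COc1cc(O)c(C#Cc2ccccc2Br)cc1[N+](=O)[O-] | intermediate
5 | 2-(2-bromophenyl)-6-methoxy-5-nitrobenzofuran | COc1cc2oc(-c3ccccc3Br)cc2cc1[N+](=O)[O-] | intermediate
6 | 2-(2-bromophenyl)-5-methoxy-6H-furo[3,2-e]indole (O3, N6; furan O on indole C5', furan C1 on indole C4', OMe on C7') | COc1cc2oc(-c3ccccc3Br)cc2c2cc[nH]c12 | intermediate
7 | 2-(2-bromophenyl)-5-methoxy-6-tosyl-6H-furo[3,2-e]indole | COc1cc2oc(-c3ccccc3Br)cc2c2ccn(S(=O)(=O)c3ccc(C)cc3)c12 | intermediate
8 | 2-(2-bromophenyl)-5-methoxy-1-nitro-6-tosyl-6H-furo[3,2-e]indole | COc1cc2oc(-c3ccccc3Br)c([N+](=O)[O-])c2c2ccn(S(=O)(=O)c3ccc(C)cc3)c12 | intermediate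
9 | acetaldehyde | CC=O | starting material
10 | 1,3,5-trimethyl-1,3,5-triazinane | CN1CN(C)CN(C)C1 | starting material
11 | [(2S)-2-(2-bromophenyl)-5-methoxy-1-nitro-6-tosyl-1,2-dihydro-6H-furo[3,2-e]indol-2-yl]acetaldehyde (C4a S; nitro-bearing C9a as epimers) | COc1cc2c(c3ccn(S(=O)(=O)c4ccc(C)cc4)c13)C([N+](=O)[O-])[C@@](CC=O)(O2)c1ccccc1Br | intermediate
12 | N-methylmethanimine | C=NC | intermediate
13 | cis-fused piperidine hemiaminal: C4H2–C3H(OH)–N2(Me)–C1H2 bridging furan C2 (C4a, S, with 2-bromophenyl) and furan C1 (C9a, R, with NO2) of the 6-tosyl dihydrofuroindole; nitro cis to aryl; C3 epimers | COc1cc2c(c3ccn(S(=O)(=O)c4ccc(C)cc4)c13)[C@@]1([N+](=O)[O-])CN(C)C(O)C[C@]1(O2)c1ccccc1Br | intermediate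
14 | (4aS,9aR)-4a-(2-bromophenyl)-2-methyl-9a-nitro piperidine cis-fused to the 6-tosyl dihydrofuroindole | COc1cc2c(c3ccn(S(=O)(=O)c4ccc(C)cc4)c13)[C@@]1([N+](=O)[O-])CN(C)CC[C@]1(O2)c1ccccc1Br | intermediate
15 | (4aS,9aR)-9a-amino-4a-(2-bromophenyl)-2-methyl piperidine cis-fused to the 6-tosyl dihydrofuroindole | COc1cc2c(c3ccn(S(=O)(=O)c4ccc(C)cc4)c13)[C@@]1(N)CN(C)CC[C@]1(O2)c1ccccc1Br | intermediate
16 | (4aS,9aR)-1'-tosyl-3'-de(dimethylaminomethyl) target (benzofuro-indoline propellane with N-methylpiperidine) | COc1cc2c(c3ccn(S(=O)(=O)c4ccc(C)cc4)c13)[C@@]13CN(C)CC[C@]1(O2)c1ccccc1N3 | intermediate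
17 | (4aS,9aR)-3'-de(dimethylaminomethyl) target | COc1cc2c(c3cc[nH]c13)[C@@]13CN(C)CC[C@]1(O2)c1ccccc1N3 | intermediate
18 | CNP0318114.2, (4aS,9aR) | COc1cc2c(c3c(CN(C)C)c[nH]c13)[C@@]13CN(C)CC[C@]1(O2)c1ccccc1N3 | target

**Step count**

Total steps: 11. Longest linear sequence: 11 steps (from 1; compounds 3, 9 and 10 enter as purchased materials).

**Steps most likely to fail**

Step 6 (bears the label). The acetaldehyde enamine may be too weak a nucleophile for the tetrasubstituted, aryl-flanked furan carbon, so that aldehyde self-condensation outruns the conjugate addition. The nitronate may also expel the aryloxide and erase C4a, or the facial selectivity may be poor. The fallback uses a stoichiometric chiral azaenolate, a known Michael donor toward nitroalkenes, and sets out from 8. Acetaldehyde 9 is condensed with (S)-1-amino-2-(methoxymethyl)pyrrolidine to give the acetaldehyde SAMP hydrazone F1, which is deprotonated with LDA (LiN(i-Pr)2) in THF at −78 °C. The far more nucleophilic lithium azaenolate is added to 8 at −78 °C and the nitronate is quenched cold with AcOH, giving the hydrazone adduct F2. Its C4a diastereomers are separated by chromatography, so the sense of auxiliary control need not be predicted (the antipodal auxiliary is the alternative). Mild hydrolysis (saturated aqueous oxalic acid/Et2O, or aqueous CuCl2 if this is slow) releases the auxiliary and aldehyde 11, where the route is rejoined. 11 is then treated with 10 as in the second stage of step 6 to give 13.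

Step 5. The nitrating agent may attack the arene carbon between the two oxygen substituents or pyrrole C3', or degrade the electron-rich ring oxidatively. The fallback sets out from 7 and separates site selection from the introduction of nitrogen. Iodination with NIS (MeCN, 0 °C), a cleaner substitution on 2-arylbenzofurans, should give the furan iodide F3, which can be secured isomerically pure. Copper-catalysed ipso-substitution of iodide by nitrite (Cu powder, N,N'-dimethylethylenediamine, Bu4N+ NO2−, DMF, 90 °C), the C–I bond reacting ahead of the C–Br bond, then returns to the route at 8.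

Step 3. The vinyl Grignard reagent may be consumed by conjugate addition to the extended nitrobenzofuran π system, or the sigmatropic shift onto the crowded carbon next to furan C–H may be slow, leaving aniline and azo by-products. The fallback builds the pyrrole ring first on a plain benzene ring and the furan ring afterwards, and sets out from 1.
- Benzylation (BnBr, K2CO3, DMF) gives the benzyl ether F4.
- The Bartoli reaction is run on this simple 4-alkoxy-2-methoxynitrobenzene to give the indole F5.
- NaH/TsCl gives the N-tosylindole F6.
- Hydrogenolysis (H2, Pd/C, EtOAc) gives the phenol F7.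
- NIS iodination ortho to OH and para to OMe gives the 4-iodo-5-hydroxyindole F8.
- Sonogashira coupling/cyclisation of F8 with 3 under the conditions of step 2 rejoins the route at 7.

**Further compounds**

F1 | step 6 | (S,E)-N-ethylidene-2-(methoxymethyl)pyrrolidin-1-amine (acetaldehyde SAMP hydrazone) | C/C=N/N1CCC[C@H]1COC
F2 | step 6 | SAMP hydrazone of aldehyde 11 (C4a S; C9a epimers) | COc1cc2c(c3ccn(S(=O)(=O)c4ccc(C)cc4)c13)C([N+](=O)[O-])[C@@](C/C=N/N1CCC[C@H]1COC)(O2)c1ccccc1Br
F3 | step 5 | 2-(2-bromophenyl)-1-iodo-5-methoxy-6-tosyl-6H-furo[3,2-e]indole | COc1cc2oc(-c3ccccc3Br)c(I)c2c2ccn(S(=O)(=O)c3ccc(C)cc3)c12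
F4 | step 3 | 4-(benzyloxy)-2-methoxy-1-nitrobenzene | COc1cc(OCc2ccccc2)ccc1[N+](=O)[O-]
F5 | step 3 | 5-(benzyloxy)-7-methoxy-1H-indole | COc1cc(OCc2ccccc2)cc2cc[nH]c12
F6 | step 3 | 5-(benzyloxy)-7-methoxy-1-tosyl-1H-indole | COc1cc(OCc2ccccc2)cc2ccn(S(=O)(=O)c3ccc(C)cc3)c12
F7 | step 3 | 7-methoxy-1-tosyl-1H-indol-5-ol | COc1cc(O)cc2ccn(S(=O)(=O)c3ccc(C)cc3)c12
F8 | step 3 | 4-iodo-7-methoxy-1-tosyl-1H-indol-5-ol | COc1cc(O)c(I)c2ccn(S(=O)(=O)c3ccc(C)cc3)c12
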